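**Plan**
- Retrosynthesis: CO2H from CH2OH; the dioxane is cut at O–C3′ (hydroperoxide displacing a mesylate) and at O–C6′ (perhydrolysis of an epoxide); C6′–C7′ is cut by a B-alkyl Suzuki coupling into iodide 18 and vinyl iodide 27; C5–C10 and C8–C9 are cut together, opening rings A and B to the acyclic allenoate–diene 11; the allene goes back to a propargylic mesylate and CO.
- Enabling feature: ring B carries on its C9–C10 edge the quaternary C9 and the sp2 C10 of the ring A olefin C1=C10. The unit C1=C10–C9 is read as what remains of an allene C1=C10=C9 whose C9=C10 bond has added to a diene C5=C6–C7=C8 tied to C1 through C2–C4. The C9 methyl is carried as an activating CO2Me and reduced afterwards.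
- Forward order: chain 11 (steps 1–7), rings A and B in one operation (step 8), C6=C7 saturation, ester to methyl and side-chain union (steps 9–21), dioxane ring last (steps 22–26), acid (steps 27–28).
- Stereochemistry: a Noyori reduction sets a carbinol that is relayed to the allene axis and from there to C5 and C9; the (7Z) olefin sets C8; an Evans syn-aldol sets C2′ and C3′ (C3′ inverted on ring closure); a Shi epoxidation sets C6′ (inverted on perhydrolysis).

Key step: step 8

**Remarks**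
- Numbering: bicyclic core C1–C10 (C4 gem-dimethyl, C5 ring-fusion CH, C8 CHMe, C9 quaternary, C10 sp2). Side chain counted from the carboxyl carbon: C1′, C2′ (CHMe), C3′ (dioxane CH), C4′, C5′, C6′ (dioxane C–Me), C7′, C8′ (bonded to C9). α/β refer to the decalin drawn in the usual terpenoid orientation.
- "Bic" = (1R,2R,4aS)-1,2,5,5-tetramethyl-1,2,3,4,4a,5,6,7-octahydronaphthalen-1-yl, the bicyclic unit of 16–18 and of the target.
- Assumption: methyl 4,4-dimethyl-5-oxopentanoate (1), the Michael adduct of isobutyraldehyde and methyl acrylate, is taken as purchasable.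
- The allene axis in SMILES is written as an extended tetrahedral centre on the central allene carbon.

**Route**

Step 1
Reactants: 1 methyl 4,4-dimethyl-5-oxopentanoate
Product: 2 methyl (5E)-6-iodo-4,4-dimethylhex-5-enoate
Conditions: CrCl2, CHI3, THF, 0 °C to rt
Reagents that add atoms: iodoform, IC(I)I
Why: Takai olefination of the non-enolisable aldehyde should give the (E)-vinyl iodide through anti elimination from the gem-dichromium adduct.

Step 2
Reactants: 2 methyl (5E)-6-iodo-4,4-dimethylhex-5-enoate; 3 (Z)-prop-1-en-1-ylboronic acid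
Product: 4 methyl (5E,7Z)-4,4-dimethylnona-5,7-dienoate
Conditions: PdCl2(dppf) (cat.), K3PO4, THF/H2O, rt
Reagents that add atoms: none
Why: Suzuki–Miyaura coupling proceeds with retention at both sp2 carbons, so the (5E,7Z)-diene that later fixes C8 should be obtained geometrically pure.

Step 3
Reactants: 4 methyl (5E,7Z)-4,4-dimethylnona-5,7-dienoate
Product: 5 (5E,7Z)-N-methoxy-N,4,4-trimethylnona-5,7-dienamide
Conditions: MeNH(OMe)·HCl, iPrMgCl, THF, −20 °C
Reagents that add atoms: N,O-dimethylhydroxylamine hydrochloride, CNOC.Cl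
Why: Aminolysis of the ester by the magnesium amide (Weinreb amide formation) should leave the diene untouched.

Step 4
Reactants: 5 (5E,7Z)-N-methoxy-N,4,4-trimethylnona-5,7-dienamide; 6 tert-butyl(but-3-yn-1-yloxy)dimethylsilane
Product: 8 (9E,11Z)-1-(tert-butyldimethylsilyloxy)-8,8-dimethyltrideca-9,11-dien-3-yn-5-one, via lithium acetylide 7 (not isolated)
Conditions: 6, n-BuLi, THF, −78 °C; then 5, −78 to 0 °C
Reagents that add atoms: none
Why: Acetylide addition to a Weinreb amide stops at the chelated tetrahedral adduct, so the ynone should form without over-addition.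

Step 5
Reactants: 8 (9E,11Z)-1-(tert-butyldimethylsilyloxy)-8,8-dimethyltrideca-9,11-dien-3-yn-5-one
Product: 9 (5S,9E,11Z)-1-(tert-butyldimethylsilyloxy)-8,8-dimethyltrideca-9,11-dien-3-yn-5-ol
Conditions: RuCl[(S,S)-TsNCH(Ph)CH(Ph)NH2](p-cymene) (cat.), iPrOH, rt
Reagents that add atoms: none
Why: Noyori asymmetric transfer hydrogenation of an alkynyl ketone, with the alkynyl group in the position an aryl group would take, should give the (S)-carbinol under catalyst control.

Step 6
Reactants: 9 (5S,9E,11Z)-1-(tert-butyldimethylsilyloxy)-8,8-dimethyltrideca-9,11-dien-3-yn-5-ol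
Product: 10 (5S,9E,11Z)-1-(tert-butyldimethylsilyloxy)-8,8-dimethyltrideca-9,11-dien-3-yn-5-yl methanesulfonate
Conditions: MsCl, Et3N, CH2Cl2, −78 to 0 °C
Reagents that add atoms: methanesulfonyl chloride, CS(=O)(=O)Cl
Why: O-sulfonylation leaves the carbinol configuration unchanged.

Step 7
Reactants: 10 (5S,9E,11Z)-1-(tert-butyldimethylsilyloxy)-8,8-dimethyltrideca-9,11-dien-3-yn-5-yl methanesulfonate
Product: 11 methyl (aR,8E,10Z)-2-[2-(tert-butyldimethylsilyloxy)ethyl]-7,7-dimethyldodeca-2,3,8,10-tetraenoate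
Conditions: Pd(PPh3)4 (cat.), CO (1 atm), MeOH, 2,6-lutidine, THF, rt
Reagents that add atoms: carbon monoxide, [C-]#[O+]; methanol, CO
Why: Palladium-catalysed SN2′ alkoxycarbonylation of a propargylic mesylate: anti oxidative addition of zerovalent palladium gives an allenylpalladium, and CO insertion and methanolysis go with retention, so the (S)-centre should be transferred to the (aR)-axis.

Step 8
Reactants: 11 methyl (aR,8E,10Z)-2-[2-(tert-butyldimethylsilyloxy)ethyl]-7,7-dimethyldodeca-2,3,8,10-tetraenoate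
Product: 12 methyl (1S,2R,4aS)-1-[2-(tert-butyldimethylsilyloxy)ethyl]-2,5,5-trimethyl-1,2,4a,5,6,7-hexahydronaphthalene-1-carboxylate (core numbering: 5α-H, 8α-Me, 9β-CO2Me, olefins C1=C10 and C6=C7)
Conditions: Me2AlCl (1.2 equiv), CH2Cl2, −78 to −20 °C
Reagents that add atoms: none
Why: Me2AlCl on the ester lowers the LUMO of the conjugated allene bond C9=C10, which should add suprafacially to C5 and C8 of the s-cis diene in a concerted, asynchronous intramolecular Diels–Alder reaction with the C5–C10 bond to the sp carbon leading; the closest known type is the Lewis-acid-promoted intramolecular Diels–Alder reaction of allenic esters and allenyl ethers through the π bond remote from the tether. Ring B closes as the [4+2] cyclohexene, and ring A closes in the same event through C5–C10 as a six-membered ring (exo with respect to the diene) that keeps the tether-side allene bond as the endocyclic olefin C1=C10. C5 is set by the allene axis, because the C1–C2 bond lets the tethered diene reach only one face of C9=C10, so (aR) should become (5S). C8 is set by the (7Z) geometry, the inside methyl ending trans to the outside C4–C5 bond (8α-Me). C9 is set by the Alder endo rule, the complexed ester lying under C6–C7 (9β-CO2Me, 9α side chain). The step needs site selectivity for C9=C10 over the unactivated C1=C10 bond (secured by conjugation with the complexed ester), endo over exo orientation (secured by the Lewis acid) and retention of the Z olefin (low temperature).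

Step 9
Reactants: 12 Diels–Alder adduct
Product: 13 methyl (1S,2R,4aS)-1-[2-(tert-butyldimethylsilyloxy)ethyl]-2,5,5-trimethyl-1,2,3,4,4a,5,6,7-octahydronaphthalene-1-carboxylate
Conditions: 2-nitrobenzenesulfonylhydrazide, Et3N, CH2Cl2, rt
Reagents that add atoms: none
Why: Diimide reduction should saturate the cis-disubstituted C6=C7 bond and spare the hindered trisubstituted C1=C10 bond.

Step 10
Reactants: 13 octahydronaphthalene ester
Product: 14 {(1S,2R,4aS)-1-[2-(tert-butyldimethylsilyloxy)ethyl]-2,5,5-trimethyl-1,2,3,4,4a,5,6,7-octahydronaphthalen-1-yl}methanol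
Conditions: LiAlH4, THF, 0 °C to rt
Reagents that add atoms: none
Why: Hydride reduction of the neopentyl ester to the primary alcohol does not touch the olefin or the silyl ether.

Step 11
Reactants: 14 neopentyl alcohol
Product: 15 {(1S,2R,4aS)-1-[2-(tert-butyldimethylsilyloxy)ethyl]-2,5,5-trimethyl-1,2,3,4,4a,5,6,7-octahydronaphthalen-1-yl}methyl methanesulfonate
Conditions: MsCl, Et3N, DMAP (cat.), CH2Cl2, 0 °C
Reagents that add atoms: methanesulfonyl chloride, CS(=O)(=O)Cl
Why: O-sulfonylation activates the primary alcohol for hydride displacement.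

Step 12
Reactants: 15 neopentyl mesylate
Product: 16 tert-butyl{2-[(1R,2R,4aS)-1,2,5,5-tetramethyl-1,2,3,4,4a,5,6,7-octahydronaphthalen-1-yl]ethoxy}dimethylsilane
Conditions: LiEt3BH, THF, reflux
Reagents that add atoms: none
Why: SN2 hydride displacement of the primary mesylate by LiEt3BH (Super-Hydride reduction) should convert the former activating group into the C9 methyl without touching C9.

Step 13
Reactants: 16 silyl ether
Product: 17 2-Bic-ethan-1-ol
Conditions: Bu4NF, THF, rt
Reagents that add atoms: none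
Why: Fluoride-induced desilylation frees the primary alcohol.

Step 14
Reactants: 17 2-Bic-ethan-1-ol
Product: 18 (1R,2R,4aS)-1-(2-iodoethyl)-1,2,5,5-tetramethyl-1,2,3,4,4a,5,6,7-octahydronaphthalene
Conditions: I2, PPh3, imidazole, CH2Cl2, 0 °C to rt
Reagents that add atoms: iodine, II
Why: Appel-type iodination of the unhindered primary alcohol under non-acidic conditions preserves the C1=C10 olefin.

Step 15
Reactants: 19 pent-3-yn-1-ol
Product: 20 pent-3-ynal
Conditions: Dess–Martin periodinane, NaHCO3, CH2Cl2, 0 °C; used crude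
Reagents that add atoms: none
Why: Dess–Martin oxidation is non-basic, so the β,γ-alkynal should not isomerise to the allenal.

Step 16
Reactants: 21 (S)-4-benzyl-3-propanoyl-1,3-oxazolidin-2-one; 20 pent-3-ynal
Product: 23 (S)-4-benzyl-3-[(2S,3R)-3-hydroxy-2-methylhept-5-ynoyl]-1,3-oxazolidin-2-one, via boron enolate 22 (not isolated)
Conditions: 21, Bu2BOTf, iPr2NEt, CH2Cl2, −78 to 0 °C; then 20, −78 to 0 °C; pH 7 buffer, MeOH, H2O2
Reagents that add atoms: none
Why: Evans syn-aldol reaction through the (Z)-boron enolate and a Zimmerman–Traxler chair should set C2′ and C3′ under auxiliary control.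

Step 17
Reactants: 23 aldol adduct
Product: 24 (2R,3R)-2-methylhept-5-yne-1,3-diol
Conditions: LiBH4, THF/MeOH, 0 °C
Reagents that add atoms: none
Why: Reductive cleavage of the imide releases the auxiliary and gives the 1,3-diol without epimerisation.

Step 18
Reactants: 24 diol
Product: 25 (2R,3R)-1-(tert-butyldiphenylsilyloxy)-2-methylhept-5-yn-3-ol
Conditions: t-BuPh2SiCl, imidazole, CH2Cl2, 0 °C
Reagents that add atoms: tert-butyl(chloro)diphenylsilane, CC(C)(C)[Si](Cl)(c1ccccc1)c1ccccc1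
Why: The bulky silyl chloride should select the primary hydroxyl.

Step 19
Reactants: 25 silyl ether alkynol
Product: 27 (2R,3R,5E)-1-(tert-butyldiphenylsilyloxy)-6-iodo-2-methylhept-5-en-3-ol, via alkenylzirconocene 26 (not isolated)
Conditions: Cp2Zr(H)Cl (2.5 equiv), THF, rt to 40 °C; then I2, 0 °C
Reagents that add atoms: iodine, II
Why: Hydrozirconation–iodination (Schwartz reagent): syn addition places zirconium on the less hindered methyl-bearing carbon after equilibration, and iodinolysis with retention should give the (E)-iodide.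

Step 20
Reactants: 18 bicyclic iodide; 27 vinyl iodide
Product: 30 (2R,3R,5E)-8-Bic-1-(tert-butyldiphenylsilyloxy)-2,6-dimethyloct-5-en-3-ol, via alkyllithium 28 (not isolated), via borate 29 (not isolated)
Conditions: 18, t-BuLi, Et2O, −78 °C; 9-MeO-9-BBN, THF, −78 °C to rt; then 27, PdCl2(dppf) (cat.), AsPh3, Cs2CO3, DMF/H2O, rt
Reagents that add atoms: none
Why: B-alkyl Suzuki–Miyaura coupling of the borate made by lithium–iodine exchange joins C7′ to C6′ with retention of the olefin geometry.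

Step 21
Reactants: 30 homoallylic alcohol
Product: 31 (2R,3R,5E)-8-Bic-1-(tert-butyldiphenylsilyloxy)-2,6-dimethyloct-5-en-3-yl methanesulfonate
Conditions: MsCl, Et3N, CH2Cl2, 0 °C
Reagents that add atoms: methanesulfonyl chloride, CS(=O)(=O)Cl
Why: O-sulfonylation with retention turns C3′–O into the leaving group for the later ring closure and removes the hydroxyl that could open the epoxide.

Step 22
Reactants: 31 mesylate
Product: 32 (2R,3R,5S,6S)-8-Bic-1-(tert-butyldiphenylsilyloxy)-5,6-epoxy-2,6-dimethyloctan-3-yl methanesulfonate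
Conditions: 1,2:4,5-di-O-isopropylidene-β-L-erythro-2,3-hexodiulo-2,6-pyranose (cat.), KHSO5 (as 2KHSO5·KHSO4·K2SO4), K2CO3, Bu4NHSO4, MeCN/CH2(OMe)2/aq. Na2B4O7, 0 °C
Reagents that add atoms: potassium peroxymonosulfate, [K+].[O-]S(=O)(=O)OO
Why: Shi epoxidation through the spiro dioxirane transition state should deliver oxygen under reagent control to one face of the unhindered (E)-trisubstituted side-chain olefin, while the C1=C10 olefin flanked by C9 and C5 reacts more slowly.

Step 23
Reactants: 32 epoxy mesylate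
Product: 33 (2R,3R,5S,6R)-8-Bic-1-(tert-butyldiphenylsilyloxy)-6-hydroperoxy-5-hydroxy-2,6-dimethyloctan-3-yl methanesulfonate
Conditions: H2O2 (ethereal, excess), H3PMo12O40 (cat.), Et2O, rt
Reagents that add atoms: hydrogen peroxide, OO
Why: Acid-catalysed perhydrolysis of a trisubstituted epoxide: H2O2 attacks the tertiary carbon from the back side, so C6′ should be inverted to the configuration of the target.

Step 24
Reactants: 33 hydroperoxy mesylate
Product: 34 (3R,4S,6S)-3-(2-Bic-ethyl)-6-[(2R)-1-(tert-butyldiphenylsilyloxy)propan-2-yl]-3-methyl-1,2-dioxan-4-ol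
Conditions: KOtBu (1.05 equiv), 18-crown-6, toluene, 0 °C
Reagents that add atoms: none
Why: Intramolecular 6-exo-tet alkylation of the hydroperoxide anion on the secondary mesylate closes the 1,2-dioxane with inversion at C3′.

Step 25
Reactants: 34 dioxanol
Product: 35 (3R,6S)-3-(2-Bic-ethyl)-6-[(2R)-1-(tert-butyldiphenylsilyloxy)propan-2-yl]-3-methyl-3,6-dihydro-1,2-dioxine
Conditions: Martin sulfurane Ph2S[OC(CF3)2Ph]2, CH2Cl2, rt
Reagents that add atoms: none
Why: Martin sulfurane dehydration can only eliminate towards C4′ because C6′ carries no hydrogen, so the ring hydroxyl left by the epoxide should be removed as the C4′=C5′ olefin under neutral conditions.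

Step 26
Reactants: 35 dihydrodioxine
Product: 36 (3R,6S)-3-(2-Bic-ethyl)-6-[(2R)-1-(tert-butyldiphenylsilyloxy)propan-2-yl]-3-methyl-1,2-dioxane
Conditions: 2-nitrobenzenesulfonylhydrazide, Et3N, CH2Cl2, rt
Reagents that add atoms: none
Why: Diimide reduction saturates the cis ring olefin without cleaving the O–O bond or reducing the C1=C10 olefin.

Step 27
Reactants: 36 silyl ether dioxane
Product: 37 (2R)-2-[(3S,6R)-6-(2-Bic-ethyl)-6-methyl-1,2-dioxan-3-yl]propan-1-ol
Conditions: HF·pyridine, THF/pyridine, 0 °C to rt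
Reagents that add atoms: none
Why: Buffered fluoride desilylation frees the primary alcohol without base that could fragment the peroxide.

Step 28
Reactants: 37 primary alcohol
Product: 39 mycaperoxide H, (2S)-2-[(3S,6R)-6-(2-Bic-ethyl)-6-methyl-1,2-dioxan-3-yl]propanoic acid, via aldehyde 38 (not isolated)
Conditions: 2,2,6,6-tetramethylpiperidin-1-oxyl (cat.), PhI(OAc)2, MeCN/H2O (pH 7 buffer), rt
Reagents that add atoms: water, O
Why: Oxoammonium oxidation of the alcohol to the aldehyde and of its hydrate to the acid runs under non-basic conditions, so C2′ should not epimerise and the β-peroxy carbonyl should not eliminate.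

**Compound list**
1 | methyl 4,4-dimethyl-5-oxopentanoate | COC(=O)CCC(C)(C)C=O | starting material
2 | methyl (5E)-6-iodo-4,4-dimethylhex-5-enoate | COC(=O)CCC(C)(C)/C=C/I | intermediate
3 | (Z)-prop-1-en-1-ylboronic acid | C/C=C\B(O)O | starting material
4 | methyl (5E,7Z)-4,4-dimethylnona-5,7-dienoate | COC(=O)CCC(C)(C)/C=C/C=C\C | intermediate
5 | (5E,7Z)-N-methoxy-N,4,4-trimethylnona-5,7-dienamide | CON(C)C(=O)CCC(C)(C)/C=C/C=C\C | intermediate
6 | tert-butyl(but-3-yn-1-yloxy)dimethylsilane | C#CCCO[Si](C)(C)C(C)(C)C | starting material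
7 | [4-(tert-butyldimethylsilyloxy)but-1-yn-1-yl]lithium | [Li]C#CCCO[Si](C)(C)C(C)(C)C | intermediate
8 | (9E,11Z)-1-(tert-butyldimethylsilyloxy)-8,8-dimethyltrideca-9,11-dien-3-yn-5-one | CC(C)(C)[Si](C)(C)OCCC#CC(=O)CCC(C)(C)/C=C/C=C\C | intermediate
9 | (5S,9E,11Z)-1-(tert-butyldimethylsilyloxy)-8,8-dimethyltrideca-9,11-dien-3-yn-5-ol | CC(C)(C)[Si](C)(C)OCCC#C[C@@H](O)CCC(C)(C)/C=C/C=C\C | intermediate
10 | (5S,9E,11Z)-1-(tert-butyldimethylsilyloxy)-8,8-dimethyltrideca-9,11-dien-3-yn-5-yl methanesulfonate | CC(C)(C)[Si](C)(C)OCCC#C[C@@H](OS(C)(=O)=O)CCC(C)(C)/C=C/C=C\C | intermediate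
11 | methyl (aR,8E,10Z)-2-[2-(tert-butyldimethylsilyloxy)ethyl]-7,7-dimethyldodeca-2,3,8,10-tetraenoate | COC(=O)C(CCO[Si](C)(C)C(C)(C)C)=[C@]=C([H])CCC(C)(C)/C=C/C=C\C | intermediate
12 | methyl (1S,2R,4aS)-1-[2-(tert-butyldimethylsilyloxy)ethyl]-2,5,5-trimethyl-1,2,4a,5,6,7-hexahydronaphthalene-1-carboxylate | CC(C)(C)[Si](C)(C)OCC[C@@]1(C(=O)OC)C2=CCCC(C)(C)[C@@H]2C=C[C@H]1C | intermediate
13 | methyl (1S,2R,4aS)-1-[2-(tert-butyldimethylsilyloxy)ethyl]-2,5,5-trimethyl-1,2,3,4,4a,5,6,7-octahydronaphthalene-1-carboxylate | CC(C)(C)[Si](C)(C)OCC[C@@]1(C(=O)OC)C2=CCCC(C)(C)[C@@H]2CC[C@H]1C | intermediate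
14 | {(1S,2R,4aS)-1-[2-(tert-butyldimethylsilyloxy)ethyl]-2,5,5-trimethyl-1,2,3,4,4a,5,6,7-octahydronaphthalen-1-yl}methanol | CC(C)(C)[Si](C)(C)OCC[C@@]1(CO)C2=CCCC(C)(C)[C@@H]2CC[C@H]1C | intermediate
15 | {(1S,2R,4aS)-1-[2-(tert-butyldimethylsilyloxy)ethyl]-2,5,5-trimethyl-1,2,3,4,4a,5,6,7-octahydronaphthalen-1-yl}methyl methanesulfonate | CC(C)(C)[Si](C)(C)OCC[C@@]1(COS(C)(=O)=O)C2=CCCC(C)(C)[C@@H]2CC[C@H]1C | intermediate
16 | tert-butyl{2-[(1R,2R,4aS)-1,2,5,5-tetramethyl-1,2,3,4,4a,5,6,7-octahydronaphthalen-1-yl]ethoxy}dimethylsilane | CC(C)(C)[Si](C)(C)OCC[C@@]1(C)C2=CCCC(C)(C)[C@@H]2CC[C@H]1C | intermediate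
17 | 2-[(1R,2R,4aS)-1,2,5,5-tetramethyl-1,2,3,4,4a,5,6,7-octahydronaphthalen-1-yl]ethan-1-ol | OCC[C@@]1(C)C2=CCCC(C)(C)[C@@H]2CC[C@H]1C | intermediate
18 | (1R,2R,4aS)-1-(2-iodoethyl)-1,2,5,5-tetramethyl-1,2,3,4,4a,5,6,7-octahydronaphthalene | ICC[C@@]1(C)C2=CCCC(C)(C)[C@@H]2CC[C@H]1C | intermediate
19 | pent-3-yn-1-ol | CC#CCCO | starting material
20 | pent-3-ynal | CC#CCC=O | intermediate
21 | (S)-4-benzyl-3-propanoyl-1,3-oxazolidin-2-one | CCC(=O)N1[C@@H](Cc2ccccc2)COC1=O | starting material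
22 | dibutylboron (Z)-enolate of 21 | C/C=C(\OB(CCCC)CCCC)N1[C@@H](Cc2ccccc2)COC1=O | intermediate
23 | (S)-4-benzyl-3-[(2S,3R)-3-hydroxy-2-methylhept-5-ynoyl]-1,3-oxazolidin-2-one | CC#CC[C@@H](O)[C@H](C)C(=O)N1[C@@H](Cc2ccccc2)COC1=O | intermediate
24 | (2R,3R)-2-methylhept-5-yne-1,3-diol | CC#CC[C@@H](O)[C@H](C)CO | intermediate
25 | (2R,3R)-1-(tert-butyldiphenylsilyloxy)-2-methylhept-5-yn-3-ol | CC#CC[C@@H](O)[C@H](C)CO[Si](c1ccccc1)(c1ccccc1)C(C)(C)C | intermediate
26 | (E)-alkenylzirconocene chloride from 25 (zirconium on C6, hydroxyl as zirconium alkoxide) | C/C(=C\C[C@@H](O[Zr](Cl)(C1C=CC=C1)C1C=CC=C1)[C@H](C)CO[Si](c1ccccc1)(c1ccccc1)C(C)(C)C)[Zr](Cl)(C1C=CC=C1)C1C=CC=C1 | intermediate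
27 | (2R,3R,5E)-1-(tert-butyldiphenylsilyloxy)-6-iodo-2-methylhept-5-en-3-ol | C/C(I)=C\C[C@@H](O)[C@H](C)CO[Si](c1ccccc1)(c1ccccc1)C(C)(C)C | intermediate
28 | (2-Bic-ethyl)lithium | [Li]CC[C@@]1(C)C2=CCCC(C)(C)[C@@H]2CC[C@H]1C | intermediate
29 | lithium 9-(2-Bic-ethyl)-9-methoxy-9-boratabicyclo[3.3.1]nonane | [Li+].CO[B-]1(CC[C@@]2(C)C3=CCCC(C)(C)[C@@H]3CC[C@H]2C)C2CCCC1CCC2 | intermediate
30 | (2R,3R,5E)-8-Bic-1-(tert-butyldiphenylsilyloxy)-2,6-dimethyloct-5-en-3-ol | C/C(CC[C@@]1(C)C2=CCCC(C)(C)[C@@H]2CC[C@H]1C)=C\C[C@@H](O)[C@H](C)CO[Si](c1ccccc1)(c1ccccc1)C(C)(C)C | intermediate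
31 | (2R,3R,5E)-8-Bic-1-(tert-butyldiphenylsilyloxy)-2,6-dimethyloct-5-en-3-yl methanesulfonate | C/C(CC[C@@]1(C)C2=CCCC(C)(C)[C@@H]2CC[C@H]1C)=C\C[C@@H](OS(C)(=O)=O)[C@H](C)CO[Si](c1ccccc1)(c1ccccc1)C(C)(C)C | intermediate
32 | (2R,3R,5S,6S)-8-Bic-1-(tert-butyldiphenylsilyloxy)-5,6-epoxy-2,6-dimethyloctan-3-yl methanesulfonate | C[C@@]1(CC[C@@]2(C)C3=CCCC(C)(C)[C@@H]3CC[C@H]2C)O[C@H]1C[C@@H](OS(C)(=O)=O)[C@H](C)CO[Si](c1ccccc1)(c1ccccc1)C(C)(C)C | intermediate
33 | (2R,3R,5S,6R)-8-Bic-1-(tert-butyldiphenylsilyloxy)-6-hydroperoxy-5-hydroxy-2,6-dimethyloctan-3-yl methanesulfonate | C[C@](CC[C@@]1(C)C2=CCCC(C)(C)[C@@H]2CC[C@H]1C)(OO)[C@@H](O)C[C@@H](OS(C)(=O)=O)[C@H](C)CO[Si](c1ccccc1)(c1ccccc1)C(C)(C)C | intermediate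
34 | (3R,4S,6S)-3-(2-Bic-ethyl)-6-[(2R)-1-(tert-butyldiphenylsilyloxy)propan-2-yl]-3-methyl-1,2-dioxan-4-ol | C[C@H](CO[Si](c1ccccc1)(c1ccccc1)C(C)(C)C)[C@@H]1C[C@H](O)[C@@](C)(CC[C@@]2(C)C3=CCCC(C)(C)[C@@H]3CC[C@H]2C)OO1 | intermediate
35 | (3R,6S)-3-(2-Bic-ethyl)-6-[(2R)-1-(tert-butyldiphenylsilyloxy)propan-2-yl]-3-methyl-3,6-dihydro-1,2-dioxine | C[C@H](CO[Si](c1ccccc1)(c1ccccc1)C(C)(C)C)[C@@H]1C=C[C@@](C)(CC[C@@]2(C)C3=CCCC(C)(C)[C@@H]3CC[C@H]2C)OO1 | intermediate
36 | (3R,6S)-3-(2-Bic-ethyl)-6-[(2R)-1-(tert-butyldiphenylsilyloxy)propan-2-yl]-3-methyl-1,2-dioxane | C[C@H](CO[Si](c1ccccc1)(c1ccccc1)C(C)(C)C)[C@@H]1CC[C@@](C)(CC[C@@]2(C)C3=CCCC(C)(C)[C@@H]3CC[C@H]2C)OO1 | intermediate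
37 | (2R)-2-[(3S,6R)-6-(2-Bic-ethyl)-6-methyl-1,2-dioxan-3-yl]propan-1-ol | C[C@H](CO)[C@@H]1CC[C@@](C)(CC[C@@]2(C)C3=CCCC(C)(C)[C@@H]3CC[C@H]2C)OO1 | intermediate
38 | (2S)-2-[(3S,6R)-6-(2-Bic-ethyl)-6-methyl-1,2-dioxan-3-yl]propanal | C[C@H](C=O)[C@@H]1CC[C@@](C)(CC[C@@]2(C)C3=CCCC(C)(C)[C@@H]3CC[C@H]2C)OO1 | intermediate
39 | mycaperoxide H, (2S)-2-[(3S,6R)-6-{2-[(1R,2R,4aS)-1,2,5,5-tetramethyl-1,2,3,4,4a,5,6,7-octahydronaphthalen-1-yl]ethyl}-6-methyl-1,2-dioxan-3-yl]propanoic acid | C[C@H](C(=O)O)[C@@H]1CC[C@@](C)(CC[C@@]2(C)C3=CCCC(C)(C)[C@@H]3CC[C@H]2C)OO1 | target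

**Count**
Total steps: 28. Longest linear sequence: 23 steps (steps 1–14 and 20–28, from 1); the side-chain fragment takes 5 steps (15–19).

**Steps most likely to fail**

Step 8. The allene has no tether substituent on C10 to relay the ring fusion to C9, so endo/exo discrimination may be weak; the Z-substituted diene may also react slowly and isomerise under the Lewis acid.

Step 23. The opening may run through a free tertiary cation, with loss of configuration at C6′, a pinacol-type shift or capture by the C1=C10 olefin. Fallback: reverse the order of the two C–O bond formations. It sets out from 32. Displacement of the mesylate with 2-methoxyprop-2-yl hydroperoxide and CsOH in DMF (inversion at C3′) gives the peroxyketal F1. Aqueous acetic acid unmasks the secondary hydroperoxide F2, which under a trace of camphorsulfonic acid opens the epoxide intramolecularly at the tertiary carbon (6-endo, inversion at C6′). This returns to the route at 34 with the same two inversions.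

Step 25. The activated hydroxyl next to the peroxide-bearing quaternary carbon may ionise, leading to ring contraction or O–O fragmentation instead of clean anti elimination. Fallback: never introduce the ring hydroxyl. It sets out from 31. Cobalt-catalysed hydroperoxysilylation of the side-chain olefin (Co(acac)2, O2, Et3SiH, Mukaiyama–Isayama) places the peroxide on C6′ and hydrogen on C5′ in the silyl peroxide F3. HF·pyridine gives the hydroperoxide F4, and KOtBu/18-crown-6 closes the ring, returning to the route at 36. This radical step has no facial control, so both C6′ epimers are expected and the C6′ epimer of 36 has to be removed by chromatography.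

Further compounds
F1 | step 23 | epoxide 32 with the mesylate replaced, with inversion, by a (2-methoxypropan-2-yl)peroxy group at C3′ | C[C@@]1(CC[C@@]2(C)C3=CCCC(C)(C)[C@@H]3CC[C@H]2C)O[C@H]1C[C@H](OOC(C)(C)OC)[C@H](C)CO[Si](c1ccccc1)(c1ccccc1)C(C)(C)C
F2 | step 23 | C3′ hydroperoxide from F1 | C[C@@]1(CC[C@@]2(C)C3=CCCC(C)(C)[C@@H]3CC[C@H]2C)O[C@H]1C[C@H](OO)[C@H](C)CO[Si](c1ccccc1)(c1ccccc1)C(C)(C)C
F3 | step 25 | (2R,3R,6R)-8-Bic-1-(tert-butyldiphenylsilyloxy)-2,6-dimethyl-6-(triethylsilylperoxy)octan-3-yl methanesulfonate | C[C@](CC[C@@]1(C)C2=CCCC(C)(C)[C@@H]2CC[C@H]1C)(OO[Si](CC)(CC)CC)CC[C@@H](OS(C)(=O)=O)[C@H](C)CO[Si](c1ccccc1)(c1ccccc1)C(C)(C)C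
F4 | step 25 | (2R,3R,6R)-8-Bic-1-(tert-butyldiphenylsilyloxy)-6-hydroperoxy-2,6-dimethyloctan-3-yl methanesulfonate | C[C@](CC[C@@]1(C)C2=CCCC(C)(C)[C@@H]2CC[C@H]1C)(OO)CC[C@@H](OS(C)(=O)=O)[C@H](C)CO[Si](c1ccccc1)(c1ccccc1)C(C)(C)C
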